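**Retrosynthetic overview**
1. Last bond, C5–O: the peri 5-OH is put on the finished flavonol by C4=O-directed C–H oxygenation (new variant, 3-OH masked in the flask).
2. Ring C (O1–C2 and C3–O bonds; the only ring that is made): one-pot Claisen–Schmidt condensation / Algar–Flynn–Oyamada oxidative cyclisation of a 2'-hydroxyacetophenone with p-anisaldehyde.
3. The 2'-OH (the future O1): ketone-directed ortho C–H hydroxylation of 3',4',5'-trimethoxyacetophenone.
4. Rings A and B are bought; both ortho oxygens of the gallate-type A ring (O1 and 5-OH) come from carbonyl-directed C–H oxygenation with one Ru/iodine(III) system.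

Assumption: the target SMILES has no stereocentre (achiral, planar flavonol), so there is no enantiomer to control; the only stereocentres on the way (non-isolated dihydroflavonol 6) are racemic and are removed in the same flask.

**Route**

Step 1
Reactants: 1 methyl 3,4,5-trimethoxyphenyl ketone (3',4',5'-trimethoxyacetophenone)
Product: 3 methyl 2-hydroxy-3,4,5-trimethoxyphenyl ketone (2'-hydroxy-3',4',5'-trimethoxyacetophenone), via aryl trifluoroacetate 2 (not isolated)
Conditions: [RuCl2(p-cymene)]2 (2.5 mol%), PhI(OCOCF3)2 (1.1 equiv), TFA/TFAA 4:1, 80 °C; then H2O/MeOH, rt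
Reagents that add atoms: [bis(trifluoroacetoxy)iodo]benzene (PIFA, source of the new O), O=C(OI(OC(=O)C(F)(F)F)c1ccccc1)C(F)(F)F
Why: Ketone-directed ruthenium-catalysed ortho C–H hydroxylation (weak C=O coordination, carboxylate-assisted ruthenation, oxidation of Ru(II) to Ru(IV) by the iodine(III) reagent, C–O reductive elimination) is an established reaction of aryl ketones; the two ortho C–H bonds of 1 are equivalent, so only one regioisomer can form, and the product stays as the electron-poor ester 2, which holds back a second oxygenation and oxidation of the new p-methoxyphenol until aqueous methanol cleaves it.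

Step 2
Reactants: 3 methyl 2-hydroxy-3,4,5-trimethoxyphenyl ketone; 4 p-anisaldehyde (4-methoxybenzaldehyde)
Product: 7 flavonol 3-hydroxy-6,7,8-trimethoxy-2-(4-methoxyphenyl)-4H-chromen-4-one, via chalcone 5 (not isolated), via trans-dihydroflavonol 6 (not isolated)
Conditions: KOH (50% aq., 5 equiv), EtOH, rt, 24 h; then 30% H2O2 (3 equiv), 0 °C to rt; then 2 M HCl
Reagents that add atoms: hydrogen peroxide, OO
Why: Claisen–Schmidt condensation gives the (E)-chalcone 5 and the Algar–Flynn–Oyamada reaction (6-endo oxa-Michael closure of the phenoxide, hydroxylation of the enolate by hydroperoxide to racemic trans-6, dehydrogenation) gives the flavonol and not the aurone because C6' carries only H; the two stereocentres of 6 are lost again in the same flask.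

Step 3
Reactants: 7 flavonol 3-hydroxy-6,7,8-trimethoxy-2-(4-methoxyphenyl)-4H-chromen-4-one
Product: 10 target 3,5-dihydroxy-6,7,8-trimethoxy-2-(4-methoxyphenyl)-4H-chromen-4-one (3,5-dihydroxy-6,7,8,4'-tetramethoxyflavone), via 3-O-trifluoroacetate 8 (not isolated), via 3,5-bis(trifluoroacetate) 9 (not isolated)
Conditions: TFAA/TFA 1:3, rt, 30 min; then [RuCl2(p-cymene)]2 (5 mol%), PhI(OCOCF3)2 (1.2 equiv), 80 °C; then H2O/MeOH, rt
Reagents that add atoms: [bis(trifluoroacetoxy)iodo]benzene (PIFA, source of the new O), O=C(OI(OC(=O)C(F)(F)F)c1ccccc1)C(F)(F)F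
Why: Proposed new method: TFAA first turns the chelating, easily oxidised 3-OH into the 3-O-trifluoroacetate 8, so Ru cannot be trapped as an O3,O4-flavonolato chelate and the enol is shielded from iodine(III), the C4=O lone pair syn to C5 then directs carboxylate-assisted ruthenation of the only A-ring C–H (five-membered ruthenacycle, helped by the ortho and para OMe groups), PhI(OCOCF3)2 oxidises Ru(II) to Ru(IV) and C–O reductive elimination gives the 5-trifluoroacetate 9, whose ester groups protect the new 5-hydroxy-8-methoxy (p-methoxyphenol) unit from over-oxidation until both are solvolysed on quench; the closest known reaction type is the Ru(II)/PhI(OCOCF3)2 ketone-directed ortho C–H hydroxylation of aryl ketones and of the C5–H bond of 3-unsubstituted chromones and flavones, which has not been shown on a free 3-hydroxyflavone or with a transient O-acyl mask.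

**Compound list**
1 | 1-(3,4,5-trimethoxyphenyl)ethan-1-one (3',4',5'-trimethoxyacetophenone) | CC(=O)c1cc(OC)c(OC)c(OC)c1 | starting material
2 | 6-acetyl-2,3,4-trimethoxyphenyl trifluoroacetate | CC(=O)c1cc(OC)c(OC)c(OC)c1OC(=O)C(F)(F)F | intermediate
3 | 1-(2-hydroxy-3,4,5-trimethoxyphenyl)ethan-1-one (2'-hydroxy-3',4',5'-trimethoxyacetophenone) | CC(=O)c1cc(OC)c(OC)c(OC)c1O | intermediate
4 | 4-methoxybenzaldehyde (p-anisaldehyde) | COc1ccc(C=O)cc1 | starting material
5 | (E)-1-(2-hydroxy-3,4,5-trimethoxyphenyl)-3-(4-methoxyphenyl)prop-2-en-1-one | COc1ccc(/C=C/C(=O)c2cc(OC)c(OC)c(OC)c2O)cc1 | intermediate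
6 | (±)-trans-3-hydroxy-6,7,8-trimethoxy-2-(4-methoxyphenyl)chroman-4-one, racemic, (2R,3R) enantiomer drawn | COc1ccc(cc1)[C@H]2Oc3c(OC)c(OC)c(OC)cc3C(=O)[C@@H]2O | intermediate
7 | 3-hydroxy-6,7,8-trimethoxy-2-(4-methoxyphenyl)-4H-chromen-4-one | COc1ccc(-c2oc3c(OC)c(OC)c(OC)cc3c(=O)c2O)cc1 | intermediate
8 | 6,7,8-trimethoxy-2-(4-methoxyphenyl)-4-oxo-4H-chromen-3-yl trifluoroacetate | COc1ccc(-c2oc3c(OC)c(OC)c(OC)cc3c(=O)c2OC(=O)C(F)(F)F)cc1 | intermediate
9 | 6,7,8-trimethoxy-2-(4-methoxyphenyl)-4-oxo-4H-chromene-3,5-diyl bis(trifluoroacetate) | COc1ccc(-c2oc3c(OC)c(OC)c(OC)c(OC(=O)C(F)(F)F)c3c(=O)c2OC(=O)C(F)(F)F)cc1 | intermediate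
10 | 3,5-dihydroxy-6,7,8-trimethoxy-2-(4-methoxyphenyl)-4H-chromen-4-one (3,5-dihydroxy-6,7,8,4'-tetramethoxyflavone) | COc1ccc(-c2oc3c(OC)c(OC)c(OC)c(O)c3c(=O)c2O)cc1 | target

**Step count and risks**
Total step count: 3. Longest linear sequence: 3 steps (1 → 3 → 7 → 10); 4 enters in step 2.

The three steps most likely to fail, most risky first:

Step 3 (the proposed new step). Possible failures are incomplete acylation of O3, which leads to Ru sequestration or iodine(III) degradation of the enol, and slow ruthenation at a C–H flanked by OMe. The unmasked product can also be oxidised by left-over iodine(III), so any excess is reduced with a little Me2S before aqueous methanol is added. The fallback uses known chemistry and replaces the in-flask mask by a protect–oxidise–deprotect sequence with an isolated, acid-stable ester. It sets out from 7, which is acylated with pivaloyl chloride (Et3N, cat. DMAP, CH2Cl2) to 6,7,8-trimethoxy-2-(4-methoxyphenyl)-4-oxo-4H-chromen-3-yl pivalate F1. F1 is an ordinary non-chelating flavone and is put through the established Ru(II)/PhI(OCOCF3)2 C5–H hydroxylation of flavones in TFA/TFAA at 80 °C. This gives crude 6,7,8-trimethoxy-2-(4-methoxyphenyl)-4-oxo-5-(trifluoroacetoxy)-4H-chromen-3-yl pivalate F2, and K2CO3/MeOH under N2 then removes both esters. The sequence comes back to the route at 10.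

Step 1. Possible failures are direct iodine(III) oxidation of the electron-rich trimethoxyarene (biaryls, quinones), double oxygenation, and slow metalation next to OMe. The fallback replaces C–H activation by electrophilic halogenation and cross-coupling. It sets out from 1, and ring iodination (I2, AgO2CCF3, CH2Cl2, rt) gives 1-(2-iodo-3,4,5-trimethoxyphenyl)ethan-1-one F3. A copper-catalysed Ullmann-type hydroxylation (CuI, 1,10-phenanthroline, KOH, DMSO/H2O, 80–100 °C, then HCl) converts F3 into 3, where the route is rejoined.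

Step 2. Possible failures are slow condensation of the electron-rich aldehyde, Dakin oxidation of left-over aldehyde, aurone or ring-cleavage by-products, and base/O2 degradation of the flavonolate. The fallback replaces the Algar–Flynn–Oyamada reaction by the flavone–epoxide route. It sets out from chalcone 5, isolated by acidifying before any peroxide is added. I2 (cat.) in DMSO at 130 °C cyclises and dehydrogenates it to 6,7,8-trimethoxy-2-(4-methoxyphenyl)-4H-chromen-4-one F4. Dimethyldioxirane (acetone/CH2Cl2, 0 °C) gives the racemic cis-fused 2,3-epoxy-6,7,8-trimethoxy-2-(4-methoxyphenyl)chroman-4-one F5, which cat. p-TsOH isomerises to 7, where the route is rejoined.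

**Further compounds**
F1 | step 3 | 6,7,8-trimethoxy-2-(4-methoxyphenyl)-4-oxo-4H-chromen-3-yl pivalate | COc1ccc(-c2oc3c(OC)c(OC)c(OC)cc3c(=O)c2OC(=O)C(C)(C)C)cc1
F2 | step 3 | 6,7,8-trimethoxy-2-(4-methoxyphenyl)-4-oxo-5-(trifluoroacetoxy)-4H-chromen-3-yl pivalate | COc1ccc(-c2oc3c(OC)c(OC)c(OC)c(OC(=O)C(F)(F)F)c3c(=O)c2OC(=O)C(C)(C)C)cc1
F3 | step 1 | 1-(2-iodo-3,4,5-trimethoxyphenyl)ethan-1-one | CC(=O)c1cc(OC)c(OC)c(OC)c1I
F4 | step 2 | 6,7,8-trimethoxy-2-(4-methoxyphenyl)-4H-chromen-4-one | COc1ccc(-c2cc(=O)c3cc(OC)c(OC)c(OC)c3o2)cc1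
F5 | step 2 | (±)-2,3-epoxy-6,7,8-trimethoxy-2-(4-methoxyphenyl)chroman-4-one, racemic, cis-fused, one enantiomer drawn | COc1ccc(cc1)[C@]23O[C@H]2C(=O)c2cc(OC)c(OC)c(OC)c2O3
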